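Its constants were set for the occasion.

While crystals lie in a stirred flask, dissolved target stays at its solubility of 1.2 mM, and the rest of the solution can be reckoned from that.

    starting material ⇌ target (K1 = 1.3, k1 = 0.17 s⁻¹)
    crystals ⇌ target, rate k2*(cs2 - [target]) while solid is left; crystals form when [target] > cs2 (cs2 = 1.2 mM, k2 = 2.7 s⁻¹)
    target ⇌ isomer of the product (k3 = 0.015 s⁻¹)
    starting material ⇌ isomer of the product (K4 = 6.5, k4 = 0.023 s⁻¹)

starting material 0.050 M; time 6.0 min

- what is said of target includes crystals
- crystals is a solid; its amount is given per volume of the solution
- the reaction counts as stopped when no species that holds the starting material changes by six tenths of a point or more over the second half of the time
- run time (flask): 6.0 min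

* why nothing more happens at 6.0 min, or that something still does (forward and back rates have come level / it is still moving)
* amount of target at 6.0 min, in percent of the starting material charged
* amount of isomer of the product at 6.0 min, in percent of the starting material charged

The charge of 0.050 M is far more than that solubility, so crystals form. Balance with target then puts starting material at 0.923 mM. Balance with starting material puts isomer of the product at the solid-held level, the concentration of isomer in equilibrium with a solution kept at the solubility of target while crystals remain: 6.00 mM. In this flask that is 12.0% of the charge as isomer of the product, which leaves 86.2% as target. Isomer of the product first takes a share of 11.9% of the starting material used (kinetic control), or 5.95 mM on this charge, so it starts next to its level (thermodynamic control). Any remainder relaxes through both back routes with a half-life of 1.77 min, which is shorter than the time.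

The forecast gives forward and back rates have come level, with 86.1% target and 12.1% isomer of the product, starting from "Crystallisation is fast and pins dissolved target".

The simulation of the flask at 6.0 min gives forward and back rates have come level, with 86.0% target and 12.1% isomer of the product, and the largest change over the second half is 0.24 percentage points.

The crystals, 83.6% of the charge at 6.0 min, have the largest single effect on target: without them target stands at 14.8% instead of 86.0%.

In the neighbour flask with 0.085 M of starting material the level stays 6.00 mM, or 7.06% of that charge, but the early share makes 10.1 mM, more than the level. Relaxing that excess over 6.0 min gives 7.52%, and the neighbour flask gives 7.75%.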